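**Retrosynthetic overview**

1. The target is read as (2S,4R)-4',7-dihydroxyflavan (2,4-trans) joined from C4 to C8 of (−)-epigallocatechin (2R,3R, 2,3-cis); the last step removes seven benzyl ethers from 16.
2. 16 is opened at two bonds at once, O1–C2 of the lower pyran ring and C4(upper)–C8(lower). This gives its isomer 14, in which the upper flavan-4-yl group sits on the future O1 as an aryl ether and C2–C3 of the lower unit is a cis-epoxide.
3. Enabling feature: O1 is a phenol oxygen on C8a of the lower ring A, ortho both to C8 (which carries upper C4) and to C4a (which carries the C4–C3–C2 chain). C2 is benzylic to the lower ring B and vicinal to the C3 oxygen, and upper C4 is benzylic and para to the 7-oxygen, so one oxygen can pass the flavanyl cation to C8 and then close onto C2.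
4. 14 comes from Mitsunobu union of Z-alkene phenol 7 (from phenol 1 and aldehyde 3 through a 1,3-diarylpropyne) with flavan-4-ol 12 (from chromone 8 by asymmetric conjugate arylation), followed by Jacobsen epoxidation.
5. Ring order: upper pyran ring carried from 8 (C2 set in step 7), oxirane in step 10, lower pyran ring last in step 11.

Key step: step 11

Remark: the sense of induction of the chiral catalysts in steps 7 and 10 is taken from the closest known substrates (arylation of chromone; conversion of indene into its (1S,2R)-oxide by the (S,S)-manganese salen complex). If either proves opposite, the enantiomeric ligand is used.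

**Route**

Step 1
Reactants: 1 3,5-bis(benzyloxy)phenol
Product: 2 2-hydroxy-4,6-bis(benzyloxy)benzaldehyde
Conditions: MgCl2, Et3N, (CH2O)n, MeCN, reflux
Reagents that add atoms: paraformaldehyde (as formaldehyde), C=O
Why: Magnesium-phenoxide-directed ortho-formylation (Casnati–Skattebøl) delivers formaldehyde inside the chelate, so only an ortho position reacts, and the two ortho positions of symmetric 1 are equivalent.

Step 2
Reactants: 3 3,4,5-tris(benzyloxy)benzaldehyde
Product: 4 5-ethynyl-1,2,3-tris(benzyloxy)benzene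
Conditions: dimethyl (1-diazo-2-oxopropyl)phosphonate, K2CO3, MeOH/THF, 0 °C to rt
Reagents that add atoms: dimethyl (1-diazo-2-oxopropyl)phosphonate (Ohira–Bestmann reagent), CC(=O)C(=[N+]=[N-])P(=O)(OC)OC
Why: Ohira–Bestmann (Seyferth–Gilbert) homologation converts an aryl aldehyde into the terminal alkyne under mild base that leaves benzyl ethers untouched.

Step 3
Reactants: 2 2-hydroxy-4,6-bis(benzyloxy)benzaldehyde; 4 5-ethynyl-1,2,3-tris(benzyloxy)benzene
Product: 5 rac-1-[2-hydroxy-4,6-bis(benzyloxy)phenyl]-3-[3,4,5-tris(benzyloxy)phenyl]prop-2-yn-1-ol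
Conditions: 4 (2.2 equiv), n-BuLi (2.1 equiv), THF, −78 °C; then 2, −78 to 0 °C; aq. NH4Cl
Reagents that add atoms: none
Why: Lithium acetylide addition to an aldehyde; the first equivalent of acetylide deprotonates the phenol (that alkyne is recovered) and the second adds to the carbonyl, giving a racemic carbinol whose stereocentre is removed in step 4.

Step 4
Reactants: 5 rac-1-[2-hydroxy-4,6-bis(benzyloxy)phenyl]-3-[3,4,5-tris(benzyloxy)phenyl]prop-2-yn-1-ol
Product: 6 3,5-bis(benzyloxy)-2-{3-[3,4,5-tris(benzyloxy)phenyl]prop-2-yn-1-yl}phenol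
Conditions: Et3SiH, TFA, CH2Cl2, −40 to 0 °C
Reagents that add atoms: none
Why: Ionic hydrogenation: TFA ionises the benzylic, propargylic alcohol to an ortho-quinone-methide-type cation stabilised by three ring oxygens, and Et3SiH delivers hydride to the benzylic carbon.

Step 5
Reactants: 6 3,5-bis(benzyloxy)-2-{3-[3,4,5-tris(benzyloxy)phenyl]prop-2-yn-1-yl}phenol
Product: 7 3,5-bis(benzyloxy)-2-{(2Z)-3-[3,4,5-tris(benzyloxy)phenyl]prop-2-en-1-yl}phenol
Conditions: H2 (1 atm), Pd/CaCO3 poisoned with Pb(OAc)2, quinoline, EtOAc, rt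
Reagents that add atoms: none
Why: Lindlar semi-hydrogenation adds hydrogen syn on the catalyst surface to give the Z-alkene, and the poisoned catalyst does not cleave aryl benzyl ethers.

Step 6
Reactants: 8 7-hydroxy-4H-chromen-4-one
Product: 9 7-(benzyloxy)-4H-chromen-4-one
Conditions: BnBr, K2CO3, DMF, rt
Reagents that add atoms: benzyl bromide, BrCc1ccccc1
Why: Williamson etherification of the acidic 7-hydroxyl, which is vinylogously conjugated to the carbonyl.

Step 7
Reactants: 9 7-(benzyloxy)-4H-chromen-4-one; 10 [4-(benzyloxy)phenyl]boronic acid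
Product: 11 (2S)-7-(benzyloxy)-2-[4-(benzyloxy)phenyl]chroman-4-one
Conditions: Pd(OCOCF3)2 (5 mol%), (R)-t-BuPyOx (6 mol%), NH4PF6 (30 mol%), H2O (5 equiv), ClCH2CH2Cl, 60 °C
Reagents that add atoms: none
Why: Asymmetric conjugate addition of an arylboronic acid to a chromone by cationic divalent palladium with a pyridine-oxazoline ligand; the ligand fixes the face of aryl insertion at C2 (S), and the neutral medium avoids the chalcone ring-opening that would racemise a flavanone.

Step 8
Reactants: 11 (2S)-7-(benzyloxy)-2-[4-(benzyloxy)phenyl]chroman-4-one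
Product: 12 (2S,4S)-7-(benzyloxy)-2-[4-(benzyloxy)phenyl]chroman-4-ol (2,4-cis)
Conditions: NaBH4, THF/MeOH, 0 °C
Reagents that add atoms: none
Why: Borohydride reduction of a flavanone with axial hydride delivery, expected to give the 2,4-cis alcohol under control of the equatorial 2-aryl group.

Step 9
Reactants: 7 3,5-bis(benzyloxy)-2-{(2Z)-3-[3,4,5-tris(benzyloxy)phenyl]prop-2-en-1-yl}phenol; 12 (2S,4S)-7-(benzyloxy)-2-[4-(benzyloxy)phenyl]chroman-4-ol
Product: 13 (2S,4R)-7-(benzyloxy)-2-[4-(benzyloxy)phenyl]-4-{3,5-bis(benzyloxy)-2-[(2Z)-3-(3,4,5-tris(benzyloxy)phenyl)prop-2-en-1-yl]phenoxy}chroman (2,4-trans aryl flavan-4-yl ether)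
Conditions: PPh3, DIAD, THF, 0 °C to rt
Reagents that add atoms: none
Why: Mitsunobu etherification of a phenol with a secondary benzylic alcohol, formally with inversion at C4 (R); this centre is erased in step 11, so partial ionisation of the oxyphosphonium salt does no harm, and the flavanyl group doubles as the phenol protecting group for step 10.

Step 10
Reactants: 13 (2S,4R)-aryl flavan-4-yl ether of Z-alkene phenol 7
Product: 14 (2S,4R)-7-(benzyloxy)-2-[4-(benzyloxy)phenyl]-4-[3,5-bis(benzyloxy)-2-{[(2R,3S)-3-(3,4,5-tris(benzyloxy)phenyl)oxiran-2-yl]methyl}phenoxy]chroman (cis-epoxide; benzylic carbon S, future C2; neighbouring carbon R, future C3)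
Conditions: (S,S)-(salen)MnCl [salen = N,N'-bis(3,5-di-tert-butylsalicylidene)cyclohexane-1,2-diamine dianion] (10 mol%), NMO, mCPBA, CH2Cl2, −78 °C
Reagents that add atoms: mCPBA, O=C(OO)c1cccc(Cl)c1
Why: Jacobsen–Katsuki epoxidation of a Z-β-substituted styrene, the best substrate class for the trivalent-manganese salen catalyst, sets both epoxide carbons by catalyst-controlled side-on approach; the anhydrous low-temperature mCPBA/NMO protocol avoids hypochlorite chlorination of the electron-rich rings and limits leakage to the trans-epoxide.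

Step 11
Reactants: 14 (2S,4R)-aryl flavan-4-yl ether cis-epoxide
Product: 16 (2R,3R)-5,7-bis(benzyloxy)-8-[(2S,4R)-7-(benzyloxy)-2-(4-(benzyloxy)phenyl)chroman-4-yl]-2-[3,4,5-tris(benzyloxy)phenyl]chroman-3-ol, via C8-flavanyl epoxy phenol 15 (not isolated)
Conditions: BF3·OEt2 (0.3 equiv), CH2Cl2 (5 mM), −78 to −30 °C; Et3N quench
Reagents that add atoms: none
Why: Proposed new method: BF3 ionises the flavan-4-yl aryl ether of 14 (the cation is benzylic to the upper ring A, para to its 7-benzyloxy group and ortho to its O1), the contact ion pair recombines at the only free ortho carbon of the phenoxide (a 1,3 O-to-C shift that gives 15 after tautomerisation), and the phenol oxygen so released opens the BF3-activated cis-epoxide at benzylic C2 to form the O1–C2 bond; if instead the ether oxygen opens the epoxide first and expels the cation afterwards, C8-selective flavanylation of the resulting 5,7-di-O-benzyl flavan-3-ol leads to the same product. The closest known reactions are the acid-promoted 1,3-rearrangement of benzyl aryl ethers to ortho-benzylphenols, the Lewis-acid-mediated C8-flavanylation of benzylated flavan-3-ols by flavan-4-yl cations, and the acid-catalysed endo opening of aryl epoxides by a tethered phenol. The lower pyran ring closes in the 6-endo-tet mode (epoxide opening at the benzylic carbon) in preference to 5-exo, because only C2 can carry positive charge in a loose SN2 transition state. C2 of the lower unit (R) is set by inversion at the (S)-epoxide carbon and C3 (R) is carried over unchanged, which from the cis-epoxide gives the 2,3-cis relationship; C4 of the upper unit (R) is set by axial attack of the arene on the flavan-4-yl cation anti to the equatorial 2-aryl group, giving 2,4-trans. The step needs ortho and not para C-alkylation, secured by ion-pair proximity and by the para carbon lying between two benzyloxy groups, and it needs inversion and not ionisation at C2, secured by the low temperature and by the 3,4,5-tris(benzyloxy)phenyl ring, whose para oxygen is twisted out of conjugation by its two neighbours. The step is a pure isomerisation that turns one ether into the complete protected skeleton with one new C–C bond, one new ring and two new stereocentres.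

Step 12
Reactants: 16 hepta-O-benzyl dimer
Product: 17 (2R,3R)-8-[(2S,4R)-7-hydroxy-2-(4-hydroxyphenyl)chroman-4-yl]-2-(3,4,5-trihydroxyphenyl)chroman-3,5,7-triol (target)
Conditions: H2 (1 atm), Pd(OH)2/C, THF/MeOH, rt
Reagents that add atoms: none
Why: Hydrogenolysis of the seven aryl benzyl ethers under mild conditions, as is routine for benzylated proanthocyanidins, should leave the pyran C–O bonds, the interflavan bond and all four stereocentres untouched.

**Compound list**

1 | 3,5-bis(benzyloxy)phenol | Oc1cc(OCc2ccccc2)cc(OCc2ccccc2)c1 | starting material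
2 | 2-hydroxy-4,6-bis(benzyloxy)benzaldehyde | O=Cc1c(O)cc(OCc2ccccc2)cc1OCc1ccccc1 | intermediate
3 | 3,4,5-tris(benzyloxy)benzaldehyde | O=Cc1cc(OCc2ccccc2)c(OCc2ccccc2)c(OCc2ccccc2)c1 | starting material
4 | 5-ethynyl-1,2,3-tris(benzyloxy)benzene | C#Cc1cc(OCc2ccccc2)c(OCc2ccccc2)c(OCc2ccccc2)c1 | intermediate
5 | rac-1-[2-hydroxy-4,6-bis(benzyloxy)phenyl]-3-[3,4,5-tris(benzyloxy)phenyl]prop-2-yn-1-ol | OC(C#Cc1cc(OCc2ccccc2)c(OCc2ccccc2)c(OCc2ccccc2)c1)c1c(O)cc(OCc2ccccc2)cc1OCc1ccccc1 | intermediate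
6 | 3,5-bis(benzyloxy)-2-{3-[3,4,5-tris(benzyloxy)phenyl]prop-2-yn-1-yl}phenol | Oc1cc(OCc2ccccc2)cc(OCc2ccccc2)c1CC#Cc1cc(OCc2ccccc2)c(OCc2ccccc2)c(OCc2ccccc2)c1 | intermediate
7 | 3,5-bis(benzyloxy)-2-{(2Z)-3-[3,4,5-tris(benzyloxy)phenyl]prop-2-en-1-yl}phenol | Oc1cc(OCc2ccccc2)cc(OCc2ccccc2)c1C/C=C\c1cc(OCc2ccccc2)c(OCc2ccccc2)c(OCc2ccccc2)c1 | intermediate
8 | 7-hydroxy-4H-chromen-4-one | O=c1ccoc2cc(O)ccc12 | starting material
9 | 7-(benzyloxy)-4H-chromen-4-one | O=c1ccoc2cc(OCc3ccccc3)ccc12 | intermediate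
10 | [4-(benzyloxy)phenyl]boronic acid | OB(O)c1ccc(OCc2ccccc2)cc1 | starting material
11 | (2S)-7-(benzyloxy)-2-[4-(benzyloxy)phenyl]chroman-4-one | c5ccccc5COc1ccc([C@@H]2CC(=O)c3ccc(OCc5ccccc5)cc3O2)cc1 | intermediate
12 | (2S,4S)-7-(benzyloxy)-2-[4-(benzyloxy)phenyl]chroman-4-ol | c5ccccc5COc1ccc([C@@H]2C[C@H](O)c3ccc(OCc5ccccc5)cc3O2)cc1 | intermediate
13 | (2S,4R)-7-(benzyloxy)-2-[4-(benzyloxy)phenyl]-4-{3,5-bis(benzyloxy)-2-[(2Z)-3-(3,4,5-tris(benzyloxy)phenyl)prop-2-en-1-yl]phenoxy}chroman | c5ccccc5COc1ccc([C@@H]2C[C@@H](Oc3cc(OCc5ccccc5)cc(OCc5ccccc5)c3C/C=C\c6cc(OCc5ccccc5)c(OCc5ccccc5)c(OCc5ccccc5)c6)c3ccc(OCc5ccccc5)cc3O2)cc1 | intermediate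
14 | (2S,4R)-7-(benzyloxy)-2-[4-(benzyloxy)phenyl]-4-[3,5-bis(benzyloxy)-2-{[(2R,3S)-3-(3,4,5-tris(benzyloxy)phenyl)oxiran-2-yl]methyl}phenoxy]chroman | c5ccccc5COc1ccc([C@@H]2C[C@@H](Oc3cc(OCc5ccccc5)cc(OCc5ccccc5)c3C[C@H]4O[C@H]4c6cc(OCc5ccccc5)c(OCc5ccccc5)c(OCc5ccccc5)c6)c3ccc(OCc5ccccc5)cc3O2)cc1 | intermediate
15 | 3,5-bis(benzyloxy)-2-[(2S,4R)-7-(benzyloxy)-2-(4-(benzyloxy)phenyl)chroman-4-yl]-6-{[(2R,3S)-3-(3,4,5-tris(benzyloxy)phenyl)oxiran-2-yl]methyl}phenol | c5ccccc5COc1ccc([C@@H]2C[C@@H](c3c(OCc5ccccc5)cc(OCc5ccccc5)c(C[C@H]4O[C@H]4c6cc(OCc5ccccc5)c(OCc5ccccc5)c(OCc5ccccc5)c6)c3O)c3ccc(OCc5ccccc5)cc3O2)cc1 | intermediate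
16 | (2R,3R)-5,7-bis(benzyloxy)-8-[(2S,4R)-7-(benzyloxy)-2-(4-(benzyloxy)phenyl)chroman-4-yl]-2-[3,4,5-tris(benzyloxy)phenyl]chroman-3-ol | c5ccccc5COc1ccc([C@@H]2C[C@@H](c3c(OCc5ccccc5)cc(OCc5ccccc5)c4c3O[C@H](c3cc(OCc5ccccc5)c(OCc5ccccc5)c(OCc5ccccc5)c3)[C@H](O)C4)c3ccc(OCc5ccccc5)cc3O2)cc1 | intermediate
17 | (2R,3R)-8-[(2S,4R)-7-hydroxy-2-(4-hydroxyphenyl)chroman-4-yl]-2-(3,4,5-trihydroxyphenyl)chroman-3,5,7-triol | Oc1ccc([C@@H]2C[C@@H](c3c(O)cc(O)c4c3O[C@H](c3cc(O)c(O)c(O)c3)[C@H](O)C4)c3ccc(O)cc3O2)cc1 | target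

**Step count and risks**

Total step count: 12. Longest linear sequence: 8 steps (1 → 2 → 5 → 6 → 7 → 13 → 14 → 16 → 17).

Steps most likely to fail:

Step 11. Possible failures: Meinwald rearrangement of the epoxide before the phenol is released; C-alkylation at the para carbon; intermolecular capture of the flavanyl cation by another upper ring A; ionisation at C2 that erodes the cis selectivity. The fallback uses known chemistry, sets out from 7 and 12 and comes back at 16. Phenol 7 would be silylated (TBSCl, imidazole, DMF) to the tert-butyldimethylsilyl ether F1 and epoxidised under the conditions of step 10 to the cis-epoxide F2. TBAF buffered with AcOH would free the epoxy phenol F3, which with CSA in CH2Cl2 at −20 °C should close by 6-endo opening to 5,7,3',4',5'-penta-O-benzyl-(−)-epigallocatechin F4. F4 (used in excess) and flavan-4-ol 12 would then be joined by the established C8-selective Friedel–Crafts flavanylation (BF3·OEt2, CH2Cl2, −78 °C), which rejoins the route at 16.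

Step 10. Possible failures: leakage to the trans-epoxide through a rotating benzylic radical; slow oxygen transfer to the hindered Z-alkene; opening of the product by the acid by-product. The fallback sets out from 13 and comes back at 14. Epoxidation with dimethyldioxirane in acetone at −40 °C (concerted and stereospecific, no manganese) would give 14 together with its epoxide diastereomer, the (2S,3R)-oxirane F5. The two are diastereomers because the flavanyl ether is enantiopure, so they would be separated by chromatography on base-washed silica or preparative HPLC; the flavanyl group thus serves as a covalently bound resolving group.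

Step 9. Possible failures: ionisation of the oxyphosphonium salt of the electron-rich alcohol 12, leading to elimination to the flav-3-ene or to C- instead of O-alkylation. The fallback sets out from 7 and 12 and comes back at 15 and from there at 16. Direct ortho-selective Friedel–Crafts flavanylation of 7 with 12 (BF3·OEt2, CH2Cl2, −78 °C) would give the C-flavanyl Z-alkene phenol F6. Acetylation (Ac2O, pyridine, DMAP) would give the aryl acetate F7, and epoxidation as in step 10 the epoxy acetate F8. Hydrazine acetate in DMF at 0 °C would remove the acetate to give 15, which with CSA in CH2Cl2 at −20 °C should close to 16.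

**Further compounds**

F1 | step 11 | tert-butyl{3,5-bis(benzyloxy)-2-[(2Z)-3-(3,4,5-tris(benzyloxy)phenyl)prop-2-en-1-yl]phenoxy}dimethylsilane | CC(C)(C)[Si](C)(C)Oc1cc(OCc2ccccc2)cc(OCc2ccccc2)c1C/C=C\c1cc(OCc2ccccc2)c(OCc2ccccc2)c(OCc2ccccc2)c1
F2 | step 11 | tert-butyl[3,5-bis(benzyloxy)-2-{[(2R,3S)-3-(3,4,5-tris(benzyloxy)phenyl)oxiran-2-yl]methyl}phenoxy]dimethylsilane | CC(C)(C)[Si](C)(C)Oc1cc(OCc2ccccc2)cc(OCc2ccccc2)c1C[C@H]3O[C@H]3c4cc(OCc2ccccc2)c(OCc2ccccc2)c(OCc2ccccc2)c4
F3 | step 11 | 3,5-bis(benzyloxy)-2-{[(2R,3S)-3-(3,4,5-tris(benzyloxy)phenyl)oxiran-2-yl]methyl}phenol | Oc1cc(OCc2ccccc2)cc(OCc2ccccc2)c1C[C@H]3O[C@H]3c4cc(OCc2ccccc2)c(OCc2ccccc2)c(OCc2ccccc2)c4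
F4 | step 11 | (2R,3R)-5,7-bis(benzyloxy)-2-[3,4,5-tris(benzyloxy)phenyl]chroman-3-ol (penta-O-benzyl-(−)-epigallocatechin) | O[C@@H]1Cc2c(OCc3ccccc3)cc(OCc3ccccc3)cc2O[C@@H]1c4cc(OCc5ccccc5)c(OCc5ccccc5)c(OCc5ccccc5)c4
F5 | step 10 | (2S,4R)-7-(benzyloxy)-2-[4-(benzyloxy)phenyl]-4-[3,5-bis(benzyloxy)-2-{[(2S,3R)-3-(3,4,5-tris(benzyloxy)phenyl)oxiran-2-yl]methyl}phenoxy]chroman | c5ccccc5COc1ccc([C@@H]2C[C@@H](Oc3cc(OCc5ccccc5)cc(OCc5ccccc5)c3C[C@@H]4O[C@@H]4c6cc(OCc5ccccc5)c(OCc5ccccc5)c(OCc5ccccc5)c6)c3ccc(OCc5ccccc5)cc3O2)cc1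
F6 | step 9 | 3,5-bis(benzyloxy)-2-[(2S,4R)-7-(benzyloxy)-2-(4-(benzyloxy)phenyl)chroman-4-yl]-6-[(2Z)-3-(3,4,5-tris(benzyloxy)phenyl)prop-2-en-1-yl]phenol | c5ccccc5COc1ccc([C@@H]2C[C@@H](c3c(OCc5ccccc5)cc(OCc5ccccc5)c(C/C=C\c6cc(OCc5ccccc5)c(OCc5ccccc5)c(OCc5ccccc5)c6)c3O)c3ccc(OCc5ccccc5)cc3O2)cc1
F7 | step 9 | 3,5-bis(benzyloxy)-2-[(2S,4R)-7-(benzyloxy)-2-(4-(benzyloxy)phenyl)chroman-4-yl]-6-[(2Z)-3-(3,4,5-tris(benzyloxy)phenyl)prop-2-en-1-yl]phenyl acetate | c5ccccc5COc1ccc([C@@H]2C[C@@H](c3c(OCc5ccccc5)cc(OCc5ccccc5)c(C/C=C\c6cc(OCc5ccccc5)c(OCc5ccccc5)c(OCc5ccccc5)c6)c3OC(C)=O)c3ccc(OCc5ccccc5)cc3O2)cc1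
F8 | step 9 | 3,5-bis(benzyloxy)-2-[(2S,4R)-7-(benzyloxy)-2-(4-(benzyloxy)phenyl)chroman-4-yl]-6-{[(2R,3S)-3-(3,4,5-tris(benzyloxy)phenyl)oxiran-2-yl]methyl}phenyl acetate | c5ccccc5COc1ccc([C@@H]2C[C@@H](c3c(OCc5ccccc5)cc(OCc5ccccc5)c(C[C@H]4O[C@H]4c6cc(OCc5ccccc5)c(OCc5ccccc5)c(OCc5ccccc5)c6)c3OC(C)=O)c3ccc(OCc5ccccc5)cc3O2)cc1
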